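## The problem

The target 22 is a benzylic ester joining two highly substituted benzene rings. Ring A is a methyl 2,4-dihydroxy-3-methylbenzoate that carries the CH2O group at C6. Ring B is the 3-formyl-2,4-dihydroxy-6-methylbenzoyl unit. There is no stereocenter, so the task is one of regiochemistry and functional-group tolerance. Ring B needs its formyl group at C3, between the two oxygens, and not at the similarly activated C5; ring A has two methyl groups, and only the one at C6 may be functionalised. The CH2–O–C(=O) link lies ortho to the ring A methyl ester, so a free benzylic alkoxide or harsh acid invites closure to the phthalide, and hydrogenolysis would cut the same bond. The aldehyde flanked by two phenols does not tolerate strong base or oxidants, and the ring B carboxyl is di-ortho-substituted, which makes acyl substitution there slow. The feature that opens the route lies in ring B: the C3 formyl carbon and the C4 hydroxyl are neighbours, and C3 has the C2 oxygen on its other side. That is the polarity of a 3-alkoxyaryne across C3–C4, which takes an oxygen nucleophile at C4 and a carbon electrophile at C3.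

## Retrosynthesis

**22 from 21.** The last operation breaks only three O–CH2OCH3 acetal bonds (ring A C2 and C4, ring B C2). Acetal protection is preferred to benzyl ethers, whose hydrogenolysis would also cleave the benzylic ester, and to silyl ethers, which would not survive fluoride one step earlier. The forward step must be acidic enough for three aryl MOM ethers and still leave the benzylic ester, the methyl ester and the aldehyde intact.

**21 from 16 and 17.** Two ring B bonds are cut together: C3–CHO and C4–O. Cutting only the C3–C bond would mean an electrophilic formylation that has to choose between C3 and C5 of ring B and also avoid the more electron-rich ring A. The double cut replaces the aldehyde by a silyl group at C3 and the phenol by a triflate at C4, so the carbon arrives where silicon sat. Precursor 16 holds no aldehyde and no free phenol, so the esterification and all protecting-group work are finished before the sensitive salicylaldehyde exists. The forward reaction must generate the C3–C4 aryne under conditions that spare two esters and three acetals, and the oxygen of 17 must add at C4 only.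

**16 from 11 and 15.** The cut is the O–CH2 bond of the benzylic ester. The neighbouring cut at the acyl C–O bond would need a ring A benzylic alcohol, which would lactonise onto the adjacent methyl ester, and an acyl donor shielded by two ortho substituents. Alkylating the carboxylate of 11 with bromide 15 moves the bond formation to the unhindered CH2 and divides the molecule into two halves of similar size. It needs a base too weak to disturb the silyl triflate.

**15 from 13 and 12.** The C–Br bond and then the two O–MOM bonds are cut. Only the C6 methyl group is ortho to the ester, so deprotonation gives an ester-stabilised benzylic anion there and leaves the C3 methyl alone; radical bromination could not make this distinction. Ester 12 is bought with every ring A carbon in place.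

**11 from 10, 9 and 8.** The allyl–oxygen bond of the ester, the C2 O–MOM bond and the C4 O–S bond are cut in turn. The acid is released last and under neutral conditions because the silyl triflate would not survive saponification of a hindered ester. In diol 8 the two phenols differ: the C2 hydroxyl is hydrogen-bonded to the ester carbonyl, so sulfonylation should take the C4 hydroxyl, and the C2 hydroxyl is then capped as the acetal that later polarises the aryne.

**8 from 6, 4, 2 and 1.** The ring B C1–carboxyl bond and the C3–Si bond are cut. Both come from directed ortho-metalation of the bis-MOM ether 2 of orcinol 1. The first lithiation goes between the two oxygens (via 3) and places silicon exactly where the formyl carbon must end. With that site blocked, the second (via 5) can only go to the position flanked by oxygen and methyl, which becomes C1. Orcinol is a cheap symmetric arene that already has the methyl group and both oxygens. The two MOM groups of 6 must then be removed (via 7) without protonolysis of the C–Si bond on a very electron-rich carbon, which calls for non-protic cleavage.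

## Roads not taken

**Alternative 1:** Ring B is cut at C1–C6 and C3–C4 and built from tert-butyl acetoacetate A2 and ethyl crotonate A3. A Michael addition followed by Claisen-type closure gives the cyclic dione A1; C3 formylation and dehydrogenation would then give the aromatic ring.
- Merits: both reagents are bulk chemicals, no organolithium is needed, and C3 is the only carbon between the two carbonyl groups of A1, so the formyl position is fixed by structure. In cost, and probably in step count to the ring B skeleton, this road is better than the seven steps to acid 11.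
- Weak points: the oxidation that aromatises a 2-formyl-1,3-dione bearing an ester has to leave the aldehyde alone. The two stereocenters of A1 are made only to be destroyed. The formyl acid must then be freed from its tert-butyl ester, protected on two phenols that now have to be told apart in the presence of the aldehyde, and carried through the esterification.
- What the chosen plan sets against it: the arene is bought intact, and the aldehyde appears only after the ester bond to ring A exists, so no operation other than the final deprotection is run on the salicylaldehyde.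

**Alternative 2:** Ring B is cut at C2–C3, C4–C5 and C1–C2. Photochemical Wolff rearrangement of diazoketone A5 gives a vinylketene; 2+2 addition to siloxyalkyne A6, four-electron ring opening and six-electron closure would give phenol A4.
- Merits: one step sets every substituent of ring B, with the aldehyde masked as an acetal and the two oxygens already differentiated (C2 free, C4 silylated). In this it is better than the chosen plan, which spends steps 4 to 6 on differentiation.
- Weak points: A5 needs diazomethane chemistry on a half ester, and A6 is a labile ynol ether carrying an acetal; both take several steps. Fluoride cleavage of the 2-(trimethylsilyl)ethyl ester of A4 would also strip the silyl ether, so the differentiation is partly lost again. A benzene ring is built where a suitable one can be bought.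
- What the chosen plan sets against it: standard lithiation chemistry from orcinol, no diazo compound and no photochemical step, at a comparable overall length.

**Alternative 3:** Ring A is cut at C1–C2 and C5–C6. The bis(silyloxy) diene A8 adds to alkynoate A9, which already carries ring B on its propargylic oxygen, and loss of methanol and the silyl groups would give A7 directly.
- Merits: the ester link is made on an unhindered propargylic alcohol, with no benzylic halide and no phthalide risk. There this road is better than steps 9 and 10.
- Weak points: ring A with all its substituents is commercial as 12, so constructing it spends steps on the easy half. The hard half is untouched, because A9 still requires the C3-formylated ring B acid. A8 is a strong nucleophile and the aldehyde of A9 is an aldol acceptor, and the propargylic carboxylate can leave.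
- What the chosen plan sets against it: it puts its key step on the real problem, the placement of the formyl group in ring B, and takes ring A from the shelf.

Key step: step 11

## Route

Assumption: orcinol is used in its anhydrous form; benzoxete 19 is racemic and the geometry of the exocyclic double bond of 20 is undefined, neither of which affects 21.

Step 1
Reactants: 1 orcinol (5-methylbenzene-1,3-diol)
Product: 2 1,3-bis(methoxymethoxy)-5-methylbenzene
Conditions: NaH, MOMCl, DMF, 0 °C to rt
Reagents that add atoms: chloromethyl methyl ether, COCCl
Why: Williamson-type O-alkylation of both phenoxides; the two MOM ethers protect the phenols and serve as the directing groups for both lithiations that follow.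

Step 2
Reactants: 2 1,3-bis(methoxymethoxy)-5-methylbenzene
Product: 4 [2,6-bis(methoxymethoxy)-4-methylphenyl]trimethylsilane, via aryllithium 3 (not isolated)
Conditions: n-BuLi, THF, 0 °C; Me3SiCl, −78 °C to rt
Reagents that add atoms: chlorotrimethylsilane, C[Si](C)(C)Cl
Why: Directed ortho-metalation; the hydrogen between the two OMOM groups is the most acidic and its lithium is chelated from both sides, so silicon should enter only there, at the carbon that becomes ring B C3.

Step 3
Reactants: 4 [2,6-bis(methoxymethoxy)-4-methylphenyl]trimethylsilane
Product: 6 prop-2-en-1-yl 2,4-bis(methoxymethoxy)-6-methyl-3-(trimethylsilyl)benzoate, via aryllithium 5 (not isolated)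
Conditions: s-BuLi, TMEDA, THF, −78 °C; then added to ClCO2CH2CH=CH2, THF, −78 °C to rt
Reagents that add atoms: allyl chloroformate, C=CCOC(=O)Cl
Why: Second directed ortho-metalation with the favoured site blocked by silicon, so the two remaining ortho positions (equivalent by symmetry) are the only ones open; acylation of 5 gives a di-ortho-substituted ester that resists a second addition, and the allyl ester can later be removed under neutral conditions.

Step 4
Reactants: 6 prop-2-en-1-yl 2,4-bis(methoxymethoxy)-6-methyl-3-(trimethylsilyl)benzoate
Product: 8 prop-2-en-1-yl 2,4-dihydroxy-6-methyl-3-(trimethylsilyl)benzoate, via bis(trimethylsilyl) ether 7 (not isolated)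
Conditions: Me3SiOTf, 2,2'-bipyridyl, CH3CN, 0 °C to rt; then H2O
Reagents that add atoms: none
Why: Non-protic cleavage of aryl MOM ethers: the silyl triflate–bipyridyl pair converts each ArO–MOM into ArO–SiMe3, which water hydrolyses; strong protic acid is avoided because the silicon-bearing carbon lies between two oxygens and would be prone to protodesilylation.

Step 5
Reactants: 8 prop-2-en-1-yl 2,4-dihydroxy-6-methyl-3-(trimethylsilyl)benzoate
Product: 9 prop-2-en-1-yl 2-hydroxy-6-methyl-4-(trifluoromethylsulfonyloxy)-3-(trimethylsilyl)benzoate
Conditions: Tf2O (1.05 equiv), pyridine, CH2Cl2, −40 to 0 °C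
Reagents that add atoms: trifluoromethanesulfonic anhydride, FC(F)(F)S(=O)(=O)OS(=O)(=O)C(F)(F)F
Why: Selective O-sulfonylation of a 2,4-dihydroxybenzoate at the para hydroxyl; the C2 hydroxyl is hydrogen-bonded to the ester carbonyl and flanked on both sides, so one equivalent of anhydride should react at C4 only.

Step 6
Reactants: 9 prop-2-en-1-yl 2-hydroxy-6-methyl-4-(trifluoromethylsulfonyloxy)-3-(trimethylsilyl)benzoate
Product: 10 prop-2-en-1-yl 2-(methoxymethoxy)-6-methyl-4-(trifluoromethylsulfonyloxy)-3-(trimethylsilyl)benzoate
Conditions: MOMCl, i-Pr2NEt, CH2Cl2, 0 °C to rt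
Reagents that add atoms: chloromethyl methyl ether, COCCl
Why: O-alkylation of the remaining phenol with a highly reactive alkoxymethyl chloride and an amine base; no metal phenoxide is generated, so the oxygen next to silicon is alkylated before it can attack silicon.

Step 7
Reactants: 10 prop-2-en-1-yl 2-(methoxymethoxy)-6-methyl-4-(trifluoromethylsulfonyloxy)-3-(trimethylsilyl)benzoate
Product: 11 2-(methoxymethoxy)-6-methyl-4-(trifluoromethylsulfonyloxy)-3-(trimethylsilyl)benzoic acid
Conditions: Pd(PPh3)4 (5 mol %), morpholine, THF, rt; work-up at pH 4, used at once
Reagents that add atoms: none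
Why: Tsuji–Trost deallylation: zerovalent palladium ionises the allyl ester at the allylic carbon, remote from the hindered carbonyl, and morpholine captures the allyl fragment; the aryl triflate, shielded by the silyl group, should not undergo oxidative addition at room temperature.

Step 8
Reactants: 12 methyl 2,4-dihydroxy-3,6-dimethylbenzoate
Product: 13 methyl 2,4-bis(methoxymethoxy)-3,6-dimethylbenzoate
Conditions: NaH, MOMCl, DMF, 0 °C to rt
Reagents that add atoms: chloromethyl methyl ether, COCCl
Why: Williamson-type O-alkylation; the sodium phenoxides overcome the hydrogen bond of the C2 hydroxyl to the ester, and the acetals carry no acidic hydrogen into the lithiation and aryne steps.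

Step 9
Reactants: 13 methyl 2,4-bis(methoxymethoxy)-3,6-dimethylbenzoate
Product: 15 methyl 6-(bromomethyl)-2,4-bis(methoxymethoxy)-3-methylbenzoate, via benzylic organolithium 14 (not isolated)
Conditions: LiN(i-Pr)2, THF, −78 °C; then cannulated into BrCCl2CCl2Br, THF, −78 °C
Reagents that add atoms: 1,2-dibromo-1,1,2,2-tetrachloroethane, BrC(Cl)(Cl)C(Cl)(Cl)Br
Why: Lateral lithiation of an ortho-toluate: only the C6 methyl is conjugated with the ester, so the amide base forms the extended enolate 14 there and leaves the C3 methyl alone; bromine transfer as in enolate halogenation gives the bromide, and inverse addition keeps 14 away from 15.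

Step 10
Reactants: 11 2-(methoxymethoxy)-6-methyl-4-(trifluoromethylsulfonyloxy)-3-(trimethylsilyl)benzoic acid; 15 methyl 6-(bromomethyl)-2,4-bis(methoxymethoxy)-3-methylbenzoate
Product: 16 [2-(methoxycarbonyl)-3,5-bis(methoxymethoxy)-4-methylphenyl]methyl 2-(methoxymethoxy)-6-methyl-4-(trifluoromethylsulfonyloxy)-3-(trimethylsilyl)benzoate
Conditions: KHCO3, DMF, rt
Reagents that add atoms: none
Why: SN2 O-alkylation of a carboxylate by a benzylic bromide, the standard way to esterify a di-ortho-substituted benzoic acid because the bond forms at the unhindered CH2; bicarbonate is too weak a base to activate the silyl triflate.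

Step 11
Reactants: 16 [2-(methoxycarbonyl)-3,5-bis(methoxymethoxy)-4-methylphenyl]methyl 2-(methoxymethoxy)-6-methyl-4-(trifluoromethylsulfonyloxy)-3-(trimethylsilyl)benzoate; 17 N,N-dimethylformamide
Product: 21 [2-(methoxycarbonyl)-3,5-bis(methoxymethoxy)-4-methylphenyl]methyl 3-formyl-4-hydroxy-2-(methoxymethoxy)-6-methylbenzoate, via aryne 18 (not isolated), via benzoxete 19 (not isolated), via ortho-quinone methide 20 (not isolated)
Conditions: CsF, anhydrous 17 as solvent, rt to 50 °C; then H2O
Reagents that add atoms: water, O
Why: Fluoride attacks the silicon of 16 and triflate leaves from the neighbouring carbon, giving the ring B C3–C4 aryne 18 under conditions that esters and MOM ethers tolerate. The carbonyl oxygen of 17 adds to C4 and the C3 aryl anion closes on the iminium carbon in a 4-exo-trig sense, a formal 2+2 addition that gives benzoxete 19. This strained ring opens by a four-electron electrocyclic process to ortho-quinone methide 20; water then adds to the aminomethylidene carbon and expels dimethylamine, so C3 ends as the aldehyde, C4 as the phenol, and no ring is retained. The closest known reaction type is the insertion of arynes into the C=O bond of formamides, which gives salicylaldehydes after hydrolysis. No stereocenter remains, since the one in 19 is lost on ring opening. The step needs regioselectivity, and the inductively withdrawing C2 OMOM group secures it: it polarises the aryne so that oxygen attacks the distal C4 and negative charge builds at C3 beside the C–O bond. Water is held back until 16 is consumed so that the phenoxide of 21 cannot compete with 17 for the aryne.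

Step 12
Reactants: 21 [2-(methoxycarbonyl)-3,5-bis(methoxymethoxy)-4-methylphenyl]methyl 3-formyl-4-hydroxy-2-(methoxymethoxy)-6-methylbenzoate
Product: 22 [3,5-dihydroxy-2-(methoxycarbonyl)-4-methylphenyl]methyl 3-formyl-2,4-dihydroxy-6-methylbenzoate
Conditions: HCl (cat.), MeOH/THF, 40 °C
Reagents that add atoms: none
Why: Acid-catalysed acetal exchange (methanolysis of aryl MOM ethers); methanol traps the methoxymethyl cation as dimethoxymethane so that the free C5 position of ring A is not alkylated, and the hindered benzylic ester and the methyl ester should survive dilute acid.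

## Compound list

1 | orcinol (5-methylbenzene-1,3-diol) | Cc1cc(O)cc(O)c1 | starting material
2 | 1,3-bis(methoxymethoxy)-5-methylbenzene | COCOc1cc(C)cc(OCOC)c1 | intermediate
3 | [2,6-bis(methoxymethoxy)-4-methylphenyl]lithium | [Li]c1c(OCOC)cc(C)cc1OCOC | intermediate
4 | [2,6-bis(methoxymethoxy)-4-methylphenyl]trimethylsilane | C[Si](C)(C)c1c(OCOC)cc(C)cc1OCOC | intermediate
5 | [2,4-bis(methoxymethoxy)-6-methyl-3-(trimethylsilyl)phenyl]lithium | [Li]c1c(C)cc(OCOC)c([Si](C)(C)C)c1OCOC | intermediate
6 | prop-2-en-1-yl 2,4-bis(methoxymethoxy)-6-methyl-3-(trimethylsilyl)benzoate | C=CCOC(=O)c1c(C)cc(OCOC)c([Si](C)(C)C)c1OCOC | intermediate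
7 | prop-2-en-1-yl 6-methyl-3-(trimethylsilyl)-2,4-bis(trimethylsilyloxy)benzoate | C=CCOC(=O)c1c(C)cc(O[Si](C)(C)C)c([Si](C)(C)C)c1O[Si](C)(C)C | intermediate
8 | prop-2-en-1-yl 2,4-dihydroxy-6-methyl-3-(trimethylsilyl)benzoate | C=CCOC(=O)c1c(C)cc(O)c([Si](C)(C)C)c1O | intermediate
9 | prop-2-en-1-yl 2-hydroxy-6-methyl-4-(trifluoromethylsulfonyloxy)-3-(trimethylsilyl)benzoate | C=CCOC(=O)c1c(C)cc(OS(=O)(=O)C(F)(F)F)c([Si](C)(C)C)c1O | intermediate
10 | prop-2-en-1-yl 2-(methoxymethoxy)-6-methyl-4-(trifluoromethylsulfonyloxy)-3-(trimethylsilyl)benzoate | C=CCOC(=O)c1c(C)cc(OS(=O)(=O)C(F)(F)F)c([Si](C)(C)C)c1OCOC | intermediate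
11 | 2-(methoxymethoxy)-6-methyl-4-(trifluoromethylsulfonyloxy)-3-(trimethylsilyl)benzoic acid | OC(=O)c1c(C)cc(OS(=O)(=O)C(F)(F)F)c([Si](C)(C)C)c1OCOC | intermediate
12 | methyl 2,4-dihydroxy-3,6-dimethylbenzoate | COC(=O)c1c(C)cc(O)c(C)c1O | starting material
13 | methyl 2,4-bis(methoxymethoxy)-3,6-dimethylbenzoate | COC(=O)c1c(C)cc(OCOC)c(C)c1OCOC | intermediate
14 | {[2-(methoxycarbonyl)-3,5-bis(methoxymethoxy)-4-methylphenyl]methyl}lithium | COC(=O)c1c(C[Li])cc(OCOC)c(C)c1OCOC | intermediate
15 | methyl 6-(bromomethyl)-2,4-bis(methoxymethoxy)-3-methylbenzoate | COC(=O)c1c(CBr)cc(OCOC)c(C)c1OCOC | intermediate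
16 | [2-(methoxycarbonyl)-3,5-bis(methoxymethoxy)-4-methylphenyl]methyl 2-(methoxymethoxy)-6-methyl-4-(trifluoromethylsulfonyloxy)-3-(trimethylsilyl)benzoate | COC(=O)c1c(COC(=O)c2c(C)cc(OS(=O)(=O)C(F)(F)F)c([Si](C)(C)C)c2OCOC)cc(OCOC)c(C)c1OCOC | intermediate
17 | N,N-dimethylformamide | CN(C)C=O | starting material
18 | [2-(methoxycarbonyl)-3,5-bis(methoxymethoxy)-4-methylphenyl]methyl 2-(methoxymethoxy)-6-methyl-3,4-didehydrobenzoate (ring B C3–C4 aryne) | COC(=O)c1c(COC(=O)C2=C(OCOC)C#CC=C2C)cc(OCOC)c(C)c1OCOC | intermediate
19 | [2-(methoxycarbonyl)-3,5-bis(methoxymethoxy)-4-methylphenyl]methyl 2-(dimethylamino)-3-(methoxymethoxy)-5-methyl-2H-benzo[b]oxete-4-carboxylate (racemic) | COC(=O)c1c(COC(=O)c2c(C)cc3OC(N(C)C)c3c2OCOC)cc(OCOC)c(C)c1OCOC | intermediate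
20 | [2-(methoxycarbonyl)-3,5-bis(methoxymethoxy)-4-methylphenyl]methyl 3-[(dimethylamino)methylidene]-2-(methoxymethoxy)-6-methyl-4-oxocyclohexa-1,5-diene-1-carboxylate (double-bond geometry undefined) | COC(=O)c1c(COC(=O)C2=C(OCOC)C(=CN(C)C)C(=O)C=C2C)cc(OCOC)c(C)c1OCOC | intermediate
21 | [2-(methoxycarbonyl)-3,5-bis(methoxymethoxy)-4-methylphenyl]methyl 3-formyl-4-hydroxy-2-(methoxymethoxy)-6-methylbenzoate | COC(=O)c1c(COC(=O)c2c(C)cc(O)c(C=O)c2OCOC)cc(OCOC)c(C)c1OCOC | intermediate
22 | [3,5-dihydroxy-2-(methoxycarbonyl)-4-methylphenyl]methyl 3-formyl-2,4-dihydroxy-6-methylbenzoate (CNP0122264.0) | COC(=O)c1c(COC(=O)c2c(C)cc(O)c(C=O)c2O)cc(O)c(C)c1O | target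

## Step count and least certain steps

Total: 12 steps. Longest linear sequence: 10 steps (steps 1 to 7, then 10, 11 and 12, from orcinol 1); the ring A branch (steps 8 and 9) joins at step 10.

**Step 11 (key step).**
- What may go wrong: capture of aryne 18 by something other than 17. Candidates are fluoride, a proton source, or the phenoxide of 21 if traces of water hydrolyse 20 too early. Regiocontrol may also be incomplete, with some attack of oxygen at C3, and 20 may be intercepted by the released dimethylamine instead of being hydrolysed.
- Fallback: the silicon of 6 is used as a regiochemical marker in a different, non-aryne way. The fallback sets out from 6 and returns at 22.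
  - Ipso-iododesilylation of 6 with N-iodosuccinimide should give prop-2-en-1-yl 3-iodo-2,4-bis(methoxymethoxy)-6-methylbenzoate F1.
  - Iodine–magnesium exchange with i-PrMgCl·LiCl at low temperature and quenching with N,N-dimethylformamide should give prop-2-en-1-yl 3-formyl-2,4-bis(methoxymethoxy)-6-methylbenzoate F2.
  - Deallylation as in step 7 should give 3-formyl-2,4-bis(methoxymethoxy)-6-methylbenzoic acid F3.
  - Alkylation with 15 as in step 10 should give [2-(methoxycarbonyl)-3,5-bis(methoxymethoxy)-4-methylphenyl]methyl 3-formyl-2,4-bis(methoxymethoxy)-6-methylbenzoate F4.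
  - Acid methanolysis as in step 12 removes the four MOM ethers and rejoins the route at 22.

**Step 3.**
- What may go wrong: slow metalation beside the methyl group, with competing deprotonation at the aryl methyl or at a silicon methyl, and double addition of 5 to the chloroformate.
- Fallback: the site is fixed by a halogen. The fallback sets out from 2 and returns at 5 and thus 6.
  - Bromination of 2 with N-bromosuccinimide, which goes ortho/para to the oxygens beside the methyl group, should give 2-bromo-1,5-bis(methoxymethoxy)-3-methylbenzene F5.
  - Deprotonation between the two OMOM groups with LiN(i-Pr)2 and trapping with Me3SiCl should give [3-bromo-2,6-bis(methoxymethoxy)-4-methylphenyl]trimethylsilane F6.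
  - Bromine–lithium exchange with n-BuLi at −78 °C then gives 5 at one position only, and acylation as in step 3 returns 6.

**Step 6.**
- What may go wrong: once the C2 oxygen is deprotonated, a carbon-to-oxygen silyl shift with loss of triflate (a base-triggered aryne formation) may occur, or the alkylation of this hindered, hydrogen-bonded phenol may be sluggish.
- Fallback: the order is changed so that the triflate is installed last. The fallback sets out from 8 and returns at 10.
  - Selective silylation of the C4 hydroxyl of 8 with TBSCl and imidazole should give prop-2-en-1-yl 4-(tert-butyldimethylsilyloxy)-2-hydroxy-6-methyl-3-(trimethylsilyl)benzoate F7.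
  - NaH and MOMCl, safe here because no leaving group flanks the silicon, should give prop-2-en-1-yl 4-(tert-butyldimethylsilyloxy)-2-(methoxymethoxy)-6-methyl-3-(trimethylsilyl)benzoate F8.
  - KHF2 in methanol should remove the phenolic silyl ether and give prop-2-en-1-yl 4-hydroxy-2-(methoxymethoxy)-6-methyl-3-(trimethylsilyl)benzoate F9.
  - Triflation with Tf2O and pyridine as in step 5 gives 10.

**Step 9.**
- What may go wrong: Wurtz-type coupling of 14 with freshly formed 15, self-condensation of 14 with the ester of 13, and over-bromination.
- Fallback: a less reactive electrophile is made and activated only in the coupling. The fallback sets out from 13 (via 14) and returns at 16.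
  - Chlorine transfer from hexachloroethane to 14 should give methyl 6-(chloromethyl)-2,4-bis(methoxymethoxy)-3-methylbenzoate F10, which alkylates 14 far more slowly than the bromide does.
  - F10 is then joined to 11 with KHCO3 and catalytic NaI in DMF (iodide exchange in the flask) to give 16.

## Further compounds

F1 | step 11 | prop-2-en-1-yl 3-iodo-2,4-bis(methoxymethoxy)-6-methylbenzoate | C=CCOC(=O)c1c(C)cc(OCOC)c(I)c1OCOC
F2 | step 11 | prop-2-en-1-yl 3-formyl-2,4-bis(methoxymethoxy)-6-methylbenzoate | C=CCOC(=O)c1c(C)cc(OCOC)c(C=O)c1OCOC
F3 | step 11 | 3-formyl-2,4-bis(methoxymethoxy)-6-methylbenzoic acid | OC(=O)c1c(C)cc(OCOC)c(C=O)c1OCOC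
F4 | step 11 | [2-(methoxycarbonyl)-3,5-bis(methoxymethoxy)-4-methylphenyl]methyl 3-formyl-2,4-bis(methoxymethoxy)-6-methylbenzoate | COC(=O)c1c(COC(=O)c2c(C)cc(OCOC)c(C=O)c2OCOC)cc(OCOC)c(C)c1OCOC
F5 | step 3 | 2-bromo-1,5-bis(methoxymethoxy)-3-methylbenzene | COCOc1cc(OCOC)c(Br)c(C)c1
F6 | step 3 | [3-bromo-2,6-bis(methoxymethoxy)-4-methylphenyl]trimethylsilane | COCOc1cc(C)c(Br)c(OCOC)c1[Si](C)(C)C
F7 | step 6 | prop-2-en-1-yl 4-(tert-butyldimethylsilyloxy)-2-hydroxy-6-methyl-3-(trimethylsilyl)benzoate | C=CCOC(=O)c1c(C)cc(O[Si](C)(C)C(C)(C)C)c([Si](C)(C)C)c1O
F8 | step 6 | prop-2-en-1-yl 4-(tert-butyldimethylsilyloxy)-2-(methoxymethoxy)-6-methyl-3-(trimethylsilyl)benzoate | C=CCOC(=O)c1c(C)cc(O[Si](C)(C)C(C)(C)C)c([Si](C)(C)C)c1OCOC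
F9 | step 6 | prop-2-en-1-yl 4-hydroxy-2-(methoxymethoxy)-6-methyl-3-(trimethylsilyl)benzoate | C=CCOC(=O)c1c(C)cc(O)c([Si](C)(C)C)c1OCOC
F10 | step 9 | methyl 6-(chloromethyl)-2,4-bis(methoxymethoxy)-3-methylbenzoate | COC(=O)c1c(CCl)cc(OCOC)c(C)c1OCOC
A1 | alternative 1 | tert-butyl trans-6-methyl-2,4-dioxocyclohexane-1-carboxylate (racemic, one enantiomer drawn) | CC(C)(C)OC(=O)[C@@H]1[C@@H](C)CC(=O)CC1=O
A2 | alternative 1 | tert-butyl acetoacetate (tert-butyl 3-oxobutanoate) | CC(=O)CC(=O)OC(C)(C)C
A3 | alternative 1 | ethyl (E)-but-2-enoate (ethyl crotonate) | C/C=C/C(=O)OCC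
A4 | alternative 2 | 2-(trimethylsilyl)ethyl 3-(diethoxymethyl)-2-hydroxy-6-methyl-4-(triisopropylsilyloxy)benzoate | C[Si](C)(C)CCOC(=O)c1c(C)cc(O[Si](C(C)C)(C(C)C)C(C)C)c(C(OCC)OCC)c1O
A5 | alternative 2 | 2-(trimethylsilyl)ethyl (2E)-5-diazo-3-methyl-4-oxopent-2-enoate | C[Si](C)(C)CCOC(=O)/C=C(\C)C(=O)C=[N+]=[N-]
A6 | alternative 2 | [(3,3-diethoxyprop-1-yn-1-yl)oxy]tri(propan-2-yl)silane | CCOC(OCC)C#CO[Si](C(C)C)(C(C)C)C(C)C
A7 | alternative 3 | [3,5-dihydroxy-2-(methoxycarbonyl)-4-methylphenyl]methyl 3-formyl-2,4-bis(methoxymethoxy)-6-methylbenzoate | COC(=O)c1c(COC(=O)c2c(C)cc(OCOC)c(C=O)c2OCOC)cc(O)c(C)c1O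
A8 | alternative 3 | 1-methoxy-2-methyl-1,3-bis(trimethylsilyloxy)buta-1,3-diene (double-bond geometry undefined) | COC(O[Si](C)(C)C)=C(C)C(=C)O[Si](C)(C)C
A9 | alternative 3 | 4-methoxy-4-oxobut-2-yn-1-yl 3-formyl-2,4-bis(methoxymethoxy)-6-methylbenzoate | COC(=O)C#CCOC(=O)c1c(C)cc(OCOC)c(C=O)c1OCOC
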